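Retrosynthesis: strip the three acetates and transpose the C11=C20 alkene (from a C20 allylic alcohol); cut C1–C10 and C13–C14 together (one Diels–Alder retron that opens the six- and the ten-membered ring at once); then C2–C3 (thioester–organozinc coupling), C11–C12 and C9–C10 (vinylation, acetylide addition), and C7–C8 plus the lactone C–O (aldol–lactonisation).
Forward: the γ-lactone (C7, C8, C17, C19) is built first, C9 and the C10–C13 diene are added, the C3 zinc reagent is acylated to the C2 enone, and one intramolecular Diels–Alder closes the cyclohexene and the ten-membered ring together; reduction, transposition and acetylation finish.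
Enabling feature: in the ring C1/C10/C11/C12/C13/C14, C1 is the α-carbon and C14 the oxygen-bearing β-carbon of a C2 carbonyl (dienophile, oxygen masked as boron), C10–C13 with the C20 branch on C11 is a 2-substituted butadiene, and C2–C9 (Z alkene C5=C6, lactone) is the tether.
Stereochemistry: C17 and C8 from an auxiliary aldol, C8 carried through a tert-butyl acetal, C7 from the chair aldol, C9 from catalyst-controlled transfer hydrogenation, C1/C10/C14 from the cycloaddition (Z-boryl enone, diene face fixed by allylic strain and the tether), C2 from CBS reduction.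

Key step: step 14

Locants (briarane numbering): C1 quaternary carbon with CH3 (C15); C2, C9, C14 acetoxy carbons (C2 beside C3H2, C9 beside C8, C14 in the six-membered ring); C5(=C6) ring alkene with CH3 (C16); C7 lactone O–CH; C8 C–OH; C10 ring-fusion CH; C11(=C20) exocyclic methylene; C12, C13 ring CH2; C17 CH(CH3); C19 lactone C=O.
Remark: lactone 7 is taken as a catalogue compound.

Step 1
Reactants: 1 (R)-4-benzyl-3-propanoyl-1,3-oxazolidin-2-one; 2 ethyl glyoxylate
Product: 4 (4R)-4-benzyl-3-[(2R,3R)-4-ethoxy-3-hydroxy-2-methyl-4-oxobutanoyl]-1,3-oxazolidin-2-one, via boron enolate 3 (not isolated)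
Conditions: Bu2BOTf, i-Pr2NEt, CH2Cl2, −78 → 0 °C; then 2, −78 °C; pH 7 buffer, MeOH, H2O2
Reagents that add atoms: none
Why: Evans syn-aldol, in which the (Z)-boron enolate adds to the aldehyde through a Zimmerman–Traxler chair on the face away from the benzyl group, so the auxiliary sets C17 and C8 (both R, syn).

Step 2
Reactants: 4
Product: 5 (2R,3R)-2-hydroxy-3-methylbutanedioic acid
Conditions: LiOH, H2O2, THF/H2O, 0 °C → rt; Na2SO3; HCl to pH 1
Reagents that add atoms: lithium hydroxide, [Li+].[OH-]; hydrogen peroxide, OO
Why: Standard hydroperoxide cleavage of the imide together with saponification of the ethyl ester should leave both stereocentres untouched.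

Step 3
Reactants: 5
Product: 6 (2R)-2-[(2R,4R)-2-tert-butyl-5-oxo-1,3-dioxolan-4-yl]propanoic acid
Conditions: t-BuCHO, TsOH·H2O (cat.), H2SO4 (cat.), pentane, reflux, Dean–Stark
Reagents that add atoms: 2,2-dimethylpropanal, CC(C)(C)C=O
Why: Acid-catalysed acetalisation of the α-hydroxy acid under thermodynamic control should give the cis five-membered dioxolanone, whose tert-butyl centre stores the C8 configuration (self-regeneration of stereocentres).

Step 4
Reactants: 7 4-methyl-5,6-dihydro-2H-pyran-2-one
Product: 8 4-methyl-5,6-dihydro-2H-pyran-2-ol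
Conditions: i-Bu2AlH, CH2Cl2, −78 °C; aq. KNaC4H4O6
Reagents that add atoms: none
Why: Low-temperature hydride reduction of a lactone stops at the lactol, a masked (Z)-5-hydroxy-3-methylpent-2-enal whose alkene geometry is fixed by the ring.

Step 5
Reactants: 6; 8
Product: 11 spiro dioxolanone γ-lactone carrying the (Z)-4-hydroxy-2-methylbut-1-enyl group at C7 (C7/C8/C17 as in the target), via dilithium enolate 9 (not isolated), via hydroxy acid 10 (not isolated)
Conditions: LiN(SiMe3)2 (3.2 equiv), THF, −78 °C; 8; AcOH, −78 °C; then EDC·HCl, DMAP (cat.), CH2Cl2, 0 °C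
Reagents that add atoms: none
Why: Aldol addition of the dioxolanone enolate to the open-chain enal form of the lactol, then carbodiimide lactonisation (5-exo-trig on C19); the aldehyde should enter anti to tert-butyl (C8 with retention) and through a Zimmerman–Traxler chair with the alkenyl group equatorial and the C17 branch cis to O–Li, which sets C7 so that C6 is cis to the C8 oxygen.

Step 6
Reactants: 11
Product: 12 primary iodide of 11 (C3–I)
Conditions: I2, PPh3, imidazole, CH2Cl2, 0 °C
Reagents that add atoms: iodine, II
Why: Appel-type iodination is selective for the only primary alcohol and proceeds by SN2 at C3, remote from all stereocentres.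

Step 7
Reactants: 12; 13 tert-butyldimethyl(prop-2-yn-1-yloxy)silane
Product: 15 α-hydroxy ynone (C8–OH free; C9 ketone bonded to C≡C–CH2OTBS), via lithium acetylide 14 (not isolated)
Conditions: 13, n-BuLi, THF, −78 °C; then 12, −78 °C; AcOH, −78 → 0 °C
Reagents that add atoms: none
Why: Acetylide addition should take place at the acylal carbonyl C9, which is more electrophilic than the hindered γ-lactone, and the tetrahedral adduct should collapse only on quench, releasing pivalaldehyde and the C8 hydroxyl (acyl substitution to a ketone).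

Step 8
Reactants: 15
Product: 16 (9R)-propargylic 8,9-diol
Conditions: RuCl[(S,S)-TsDPEN](p-cymene) (cat.), HCO2H/Et3N (5:2), CH2Cl2, rt
Reagents that add atoms: none
Why: Noyori-type asymmetric transfer hydrogenation of an α,β-acetylenic ketone is catalyst-controlled, and the (S,S) catalyst is expected to give 9R with the alkyne as the directing unsaturated group.

Step 9
Reactants: 16
Product: 17 C8/C9 acetonide of 16
Conditions: 2-methoxypropene, PPTS (cat.), CH2Cl2, 0 °C → rt
Reagents that add atoms: 2-methoxypropene, COC(C)=C
Why: Acid-catalysed ketalisation of the 1,2-diol protects both oxygens for the organometallic steps without touching a stereocentre.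

Step 10
Reactants: 17
Product: 19 diene iodide (C10=C11 with C9 cis to CH2OTBS; vinyl group on C11), via alkenylzirconocene chloride 18 (not isolated)
Conditions: Cp2Zr(H)Cl, THF, rt; then ZnCl2, Pd(PPh3)4 (cat.), CH2=CHBr, rt
Reagents that add atoms: vinyl bromide, C=CBr
Why: syn-Hydrozirconation should place zirconium on C11, away from the branched C9 side, and transmetalation to zinc with Negishi coupling proceeds with retention, so C9 ends trans to the new vinyl group.

Step 11
Reactants: 20 propyne
Product: 22 (Z)-2-(2-bromoprop-1-en-1-yl)-4,4,5,5-tetramethyl-1,3,2-dioxaborolane, via dibromoborane 21 (not isolated)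
Conditions: BBr3, CH2Cl2, −78 °C → rt; then pinacol, −78 °C → rt
Reagents that add atoms: boron tribromide, BrB(Br)Br; pinacol, CC(C)(O)C(C)(C)O
Why: syn-Bromoboration of the terminal alkyne puts bromine on the internal and boron on the terminal carbon (cis), and esterification with pinacol fixes the Z bromide.

Step 12
Reactants: 22
Product: 23 S-ethyl (Z)-2-methyl-3-(4,4,5,5-tetramethyl-1,3,2-dioxaborolan-2-yl)prop-2-enethioate
Conditions: Pd(OAc)2 (cat.), Xantphos (cat.), CO (1 atm), EtSH, NaOAc, toluene, 80 °C
Reagents that add atoms: carbon monoxide, [C-]#[O+]; ethanethiol, CCS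
Why: Palladium-catalysed thiocarbonylation of the alkenyl bromide (oxidative addition, CO insertion, thiolysis) keeps the alkene geometry, so the acyl group and boron are cis.

Step 13
Reactants: 19; 23
Product: 25 trienone (C2 ketone flanked by C3H2 and the (Z)-β-boryl-α-methyl alkene C1=C14), via alkylzinc iodide 24 (not isolated)
Conditions: Zn dust, LiCl, THF, 35 °C; then 23, PdCl2(PPh3)2 (cat.), toluene/THF, rt; NH4Cl (aq)
Reagents that add atoms: none
Why: Zinc insertion into the primary C–I bond followed by Fukuyama coupling with the thioester gives the ketone without over-addition and should tolerate the lactone, the boronate and the diene.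

Step 14
Reactants: 25
Product: 26 cycloadduct (cyclohexene C11=C12 fused to the ten-membered ketone; C1/C10 as in the target; C14 bearing boron in the place of the later oxygen)
Conditions: toluene (0.002 M), BHT (cat.), 110 °C
Reagents that add atoms: none
Why: Thermal, concerted but asynchronous [4+2] cycloaddition of normal electron demand between the C10–C13 diene and the C1=C14 alkene of the enone (type 1 intramolecular Diels–Alder); the closest known types are Diels–Alder macrocyclisations that close eleven-membered carbocycles and Diels–Alder reactions of β-boryl acrylic dienophiles as masked β-hydroxy acceptors. The bond from the enone β-carbon C14 to the unsubstituted diene terminus C13 should lead (a 14-membered approach), after which the C1–C10 bond closes the six-membered ring suprafacially and with it the ten-membered ring in the fused, not the bridged, mode. C14 follows from the Z dienophile geometry (boron cis to C2, stereospecific). C10 follows from the diene face: the C9–H bond eclipses the C11 substituent (A(1,3) strain) and the tether leaves from the C8 side, so C1 adds syn to C8 and anti to the C9 oxygen, while an exo orientation of the tether carbonyl (α-methyl endo) gives the trans ring fusion that sets C1 relative to C10. The step needs fused-over-bridged regioselectivity, secured by the shorter ring, by the 1-substituent of the diene paired with the α-carbon of the enone and by a non-donating CH2OSi group on C11, and it needs cyclisation over oligomerisation, secured by high dilution; the C5=C6 alkene is unactivated and should not compete.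

Step 15
Reactants: 26
Product: 28 C2/C14 diol (2R; C14–OH in place of boron), via alcohol boronate 27 (not isolated)
Conditions: (S)-2-methyl-CBS-oxazaborolidine, catecholborane, toluene, −78 → −40 °C; then NaBO3·4H2O, THF/H2O, rt
Reagents that add atoms: sodium perborate, [Na+].[O-]OB=O
Why: CBS reduction should deliver hydride under catalyst control to the ketone flanked by quaternary C1 (large) and C3H2 (small) to give 2R without hydroborating the alkenes, and the oxidative work-up converts the C14–B bond into C14–OH with retention (1,2-migration).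

Step 16
Reactants: 28
Product: 29 C20 allylic alcohol (triol)
Conditions: Bu4NF, THF, 0 °C; NH4Cl (aq)
Reagents that add atoms: none
Why: Fluoride cleaves the primary allylic silyl ether selectively, leaving acetonide and lactone intact.

Step 17
Reactants: 29
Product: 32 exocyclic methylene diol acetonide (C11=C20), via sulfonylhydrazine 30 (not isolated), via allylic diazene 31 (not isolated)
Conditions: 2-nitrobenzenesulfonohydrazide (NBSH), PPh3, DEAD, THF, −30 °C → rt
Reagents that add atoms: none
Why: Myers reductive 1,3-transposition: Mitsunobu displacement at the primary allylic carbon, loss of sulfinic acid to the monoalkyl diazene and retro-ene loss of N2 move the alkene to C11=C20 and place hydrogen on C12; no stereocentre is formed and the hindered secondary alcohols should not react.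

Step 18
Reactants: 32
Product: 33 C2/C8/C9/C14 tetraol
Conditions: AcOH/H2O (4:1), 45 °C
Reagents that add atoms: none
Why: Mild aqueous acid hydrolysis of the acetonide should free the C8 and C9 hydroxyls without isomerising the exocyclic alkene.

Step 19
Reactants: 33
Product: 34 CNP0187723.2
Conditions: Ac2O, pyridine, DMAP (cat.), CH2Cl2, rt
Reagents that add atoms: acetic anhydride, CC(=O)OC(C)=O
Why: DMAP-catalysed acetylation should acylate the three secondary hydroxyls (C2, C9, C14) and leave the hindered tertiary C8 hydroxyl free.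

Compound list
1 | (R)-4-benzyl-3-propanoyl-1,3-oxazolidin-2-one | CCC(=O)N1C(=O)OC[C@H]1Cc1ccccc1 | starting material
2 | ethyl glyoxylate | CCOC(=O)C=O | starting material
3 | (Z)-dibutylboron enolate of 1 | CCCCB(CCCC)O/C(=C\C)N1C(=O)OC[C@H]1Cc1ccccc1 | intermediate
4 | (4R)-4-benzyl-3-[(2R,3R)-4-ethoxy-3-hydroxy-2-methyl-4-oxobutanoyl]-1,3-oxazolidin-2-one | CCOC(=O)[C@H](O)[C@@H](C)C(=O)N1C(=O)OC[C@H]1Cc1ccccc1 | intermediate
5 | (2R,3R)-2-hydroxy-3-methylbutanedioic acid | OC(=O)[C@H](O)[C@@H](C)C(=O)O | intermediate
6 | (2R)-2-[(2R,4R)-2-tert-butyl-5-oxo-1,3-dioxolan-4-yl]propanoic acid (cis acetal) | CC(C)(C)[C@@H]1O[C@H]([C@@H](C)C(=O)O)C(=O)O1 | intermediate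
7 | 4-methyl-5,6-dihydro-2H-pyran-2-one | CC1=CC(=O)OCC1 | starting material
8 | 4-methyl-5,6-dihydro-2H-pyran-2-ol (lactol) | CC1=CC(O)OCC1 | intermediate
9 | dilithium enolate–carboxylate of 6 | [Li]OC(=O)[C@H](C)C1=C(O[Li])O[C@H](C(C)(C)C)O1 | intermediate
10 | aldol hydroxy acid: 6 with the C8 hydrogen replaced by (Z)-CH(OH)CH=C(CH3)CH2CH2OH | O=C1O[C@H](C(C)(C)C)O[C@]1([C@@H](O)/C=C(/C)CCO)[C@@H](C)C(=O)O | intermediate
11 | spiro dioxolanone γ-lactone, (Z)-4-hydroxy-2-methylbut-1-enyl at C7, tert-butyl cis to C17 | O=C1O[C@H](C(C)(C)C)O[C@@]12[C@H](/C=C(/C)CCO)OC(=O)[C@@H]2C | intermediate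
12 | primary iodide of 11 | O=C1O[C@H](C(C)(C)C)O[C@@]12[C@H](/C=C(/C)CCI)OC(=O)[C@@H]2C | intermediate
13 | tert-butyldimethyl(prop-2-yn-1-yloxy)silane | C#CCO[Si](C)(C)C(C)(C)C | starting material
14 | lithium acetylide of 13 | [Li]C#CCO[Si](C)(C)C(C)(C)C | intermediate
15 | α-hydroxy ynone lactone | CC(C)(C)[Si](C)(C)OCC#CC(=O)[C@@]1(O)[C@H](/C=C(/C)CCI)OC(=O)[C@@H]1C | intermediate
16 | (9R)-propargylic 8,9-diol | CC(C)(C)[Si](C)(C)OCC#C[C@@H](O)[C@@]1(O)[C@H](/C=C(/C)CCI)OC(=O)[C@@H]1C | intermediate
17 | 8,9-acetonide of 16 | CC(C)(C)[Si](C)(C)OCC#C[C@H]1OC(C)(C)O[C@@]12[C@H](/C=C(/C)CCI)OC(=O)[C@@H]2C | intermediate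
18 | alkenylzirconocene chloride (Zr on C11, H on C10, syn) | CC(C)(C)[Si](C)(C)OC/C(=C\[C@H]1OC(C)(C)O[C@@]12[C@H](/C=C(/C)CCI)OC(=O)[C@@H]2C)[Zr](Cl)(C1C=CC=C1)C1C=CC=C1 | intermediate
19 | diene iodide (C9 cis to CH2OTBS, trans to vinyl) | C=C/C(CO[Si](C)(C)C(C)(C)C)=C/[C@H]1OC(C)(C)O[C@@]12[C@H](/C=C(/C)CCI)OC(=O)[C@@H]2C | intermediate
20 | propyne | CC#C | starting material
21 | (Z)-(2-bromoprop-1-en-1-yl)dibromoborane | C/C(Br)=C/B(Br)Br | intermediate
22 | (Z)-2-(2-bromoprop-1-en-1-yl)-4,4,5,5-tetramethyl-1,3,2-dioxaborolane | C/C(Br)=C/B1OC(C)(C)C(C)(C)O1 | intermediate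
23 | S-ethyl (Z)-2-methyl-3-(4,4,5,5-tetramethyl-1,3,2-dioxaborolan-2-yl)prop-2-enethioate | CCSC(=O)/C(C)=C\B1OC(C)(C)C(C)(C)O1 | intermediate
24 | alkylzinc iodide from 19 | C=C/C(CO[Si](C)(C)C(C)(C)C)=C/[C@H]1OC(C)(C)O[C@@]12[C@H](/C=C(/C)CC[Zn]I)OC(=O)[C@@H]2C | intermediate
25 | trienone, Diels–Alder precursor | C=C/C(CO[Si](C)(C)C(C)(C)C)=C/[C@H]1OC(C)(C)O[C@@]12[C@H](/C=C(/C)CCC(=O)/C(C)=C\B3OC(C)(C)C(C)(C)O3)OC(=O)[C@@H]2C | intermediate
26 | cycloadduct: six/ten-membered bicyclic ketone with C14 boronate | CC(C)(C)[Si](C)(C)OCC1=CC[C@H](B3OC(C)(C)C(C)(C)O3)[C@@]2(C)[C@H]1[C@H]1OC(C)(C)O[C@@]13[C@H](/C=C(/C)CCC2=O)OC(=O)[C@@H]3C | intermediate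
27 | (2R)-alcohol boronate | CC(C)(C)[Si](C)(C)OCC1=CC[C@H](B3OC(C)(C)C(C)(C)O3)[C@@]2(C)[C@H]1[C@H]1OC(C)(C)O[C@@]13[C@H](/C=C(/C)CC[C@H]2O)OC(=O)[C@@H]3C | intermediate
28 | C2/C14 diol | CC(C)(C)[Si](C)(C)OCC1=CC[C@H](O)[C@@]2(C)[C@H]1[C@H]1OC(C)(C)O[C@@]13[C@H](/C=C(/C)CC[C@H]2O)OC(=O)[C@@H]3C | intermediate
29 | C20 allylic alcohol (triol) | OCC1=CC[C@H](O)[C@@]2(C)[C@H]1[C@H]1OC(C)(C)O[C@@]13[C@H](/C=C(/C)CC[C@H]2O)OC(=O)[C@@H]3C | intermediate
30 | N-allyl-N-(2-nitrophenylsulfonyl)hydrazine | NN(CC1=CC[C@H](O)[C@@]2(C)[C@H]1[C@H]1OC(C)(C)O[C@@]13[C@H](/C=C(/C)CC[C@H]2O)OC(=O)[C@@H]3C)S(=O)(=O)c1ccccc1[N+](=O)[O-] | intermediate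
31 | allylic monoalkyl diazene | N=NCC1=CC[C@H](O)[C@@]2(C)[C@H]1[C@H]1OC(C)(C)O[C@@]13[C@H](/C=C(/C)CC[C@H]2O)OC(=O)[C@@H]3C | intermediate
32 | exocyclic methylene diol acetonide | C=C1CC[C@H](O)[C@@]2(C)[C@H]1[C@H]1OC(C)(C)O[C@@]13[C@H](/C=C(/C)CC[C@H]2O)OC(=O)[C@@H]3C | intermediate
33 | tetraol | C=C1CC[C@H](O)[C@@]2(C)[C@H]1[C@@H](O)[C@@]1(O)[C@H](/C=C(/C)CC[C@H]2O)OC(=O)[C@@H]1C | intermediate
34 | CNP0187723.2 | C=C1CC[C@H](OC(C)=O)[C@@]2(C)[C@H]1[C@@H](OC(C)=O)[C@@]1(O)[C@H](/C=C(/C)CC[C@H]2OC(C)=O)OC(=O)[C@@H]1C | target

Total step count: 19. Longest linear sequence: 16 steps (steps 1–3, 5–10, 13–19).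

Steps most likely to fail

Step 14. The cycloaddition may stall or go astray: bridged instead of fused regiochemistry, approach to the wrong diene face, endo approach of the tether carbonyl (cis ring fusion), or oligomerisation outrunning a slow medium-ring closure.

Step 5. Ring-opening of the lactol to the aldehyde may be too slow under the enolate conditions, the aldol may show poor topicity at C7, or retro-aldol may occur on warming. The fallback sets out from 6 (as its dianion 9) and lactone 7. The dianion is acylated by the lactone carbonyl at −78 °C (conjugate addition is blocked by the β,β-disubstitution), which gives keto acid F1. Catalyst-controlled CBS reduction of the C7 ketone (catecholborane) then gives hydroxy acid 10, and lactonisation as in step 5 comes back to the route at 11.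

Step 7. Chemoselectivity may be lost through attack at the lactone carbonyl, or the tetrahedral adduct may collapse early and take up a second acetylide. The fallback sets out from 6 and 8 and adds the acetylide before the lactone exists. After the aldol of step 5, acetylide 14 is added to the cold dilithium aldolate–carboxylate, in which the dioxolanone carbonyl is the only electrophilic carbonyl. Acidification and EDC lactonisation give ynone alcohol F2, and iodination (I2, PPh3, imidazole) comes back to the route at 15.

Further compounds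
F1 | step 5 | dioxolanone keto acid (C7 ketone, (Z)-enone, primary alcohol) | O=C1O[C@H](C(C)(C)C)O[C@]1(C(=O)/C=C(/C)CCO)[C@@H](C)C(=O)O
F2 | step 7 | α-hydroxy ynone lactone with free primary alcohol at C3 | CC(C)(C)[Si](C)(C)OCC#CC(=O)[C@@]1(O)[C@H](/C=C(/C)CCO)OC(=O)[C@@H]1C
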